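The constant you need isn't given, so read it from the runs first. You asked for a quick number on elm and birch, with the hunch that more nucleophile helps.

| flask | electrophile | nucleophile | remark | time |
|---|---|---|---|---|
| teal | 10 mM (fed, over 1.5 h) | 1.2 equiv | run made earlier |  |
| violet | 10 mM (fed, over 1.5 h) | 1.8 equiv | run made earlier |  |
| elm | 10 mM (fed, over 1.5 h) | 2.60 equiv |  | 3.0 h |
| birch | 10 mM (fed, over 1.5 h) | 2.00 equiv |  | 3.0 h |

1. part of the electrophile that has reacted at the end, elm
2. part of the electrophile that has reacted at the end, birch
3. what raising the equivalents of nucleophile from its lowest to its highest value here does to the part of the electrophile that has reacted (changes below 5 percentage points count as none) (it falls / no change / it rises)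

| run | time / min | electrophile / % | target / % |
|---|---|---|---|
| teal | 10.0 | 12.7 | 0.4 |
| teal | 15.0 | 14.5 | 0 |
| teal | 25.0 | 25.9 | 1.2 |
| teal | 40.0 | 39.7 | 3.2 |
| teal | 50.0 | 50.1 | 7.5 |
| teal | 80.0 | 73.4 | 12.8 |
| teal | 120 | 74.0 | 24.1 |
| violet | 10.0 | 12.2 | 1.8 |
| violet | 15.0 | 16.2 | 0.4 |
| violet | 25.0 | 25.9 | 4.2 |
| violet | 40.0 | 37.1 | 6.2 |
| violet | 50.0 | 47.2 | 8.7 |
| violet | 80.0 | 67.9 | 21.2 |
| violet | 120 | 63.1 | 33.1 |

(standard deviation of a reading: 1 percentage point)

- target is meant together with its crystals
- solid, in amounts per volume of the solution: crystals
- steps under discussion: electrophile + nucleophile -> acid set free + target; nucleophile + acid set free <-> protonated nucleophile; target <-> isomer of the product; crystals <-> target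
- percentages count the whole charge, also what has not yet gone in

Write the balance of the electrophile: what was dosed equals what is left plus what has reacted. Take the last two readings of each run. In violet, between 80.0 min and 120 min, the balance says 15.9% of the charge reacted. In teal it says 10.5%.

Divide each by the time, the mean electrophile and the mean free nucleophile. I count 2 nucleophile per electrophile reacted, one to react and one taken by the acid set free. That is my assumption from the listed steps. Violet reads 0.497 L mol⁻¹ min⁻¹ and teal 0.454 L mol⁻¹ min⁻¹. Their mean is 0.476 L mol⁻¹ min⁻¹: the pair constant, the rate divided by c(electrophile) and c(nucleophile). It is a reading and carries their scatter.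

Nucleophile can carry equivalents/2 of the charge. In elm that exceeds the whole charge, so electrophile is the limiting reagent there. Call the smaller of that share and the whole charge the reach. I guess that 0.7 of the reach reacts by the end. With 2 nucleophile lost per electrophile reacted, a steady fall puts mean c(nucleophile) that amount below its start. Multiplying by the pair constant gives a pseudo-first-order rate constant r. The share left is (1 − e^(−r·tf))/(r·tf) · e^(−r·(t − tf)), with tf the feed time and t the end.

| flask | mean c(nucleophile) | r | reacted at the end |
|---|---|---|---|
| elm | 19.0 mM | 0.00904 min⁻¹ | 69.7% |
| birch | 13.0 mM | 0.00618 min⁻¹ | 56.0% |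

The forecast gives 63% for elm and 53% for birch, both below mine, and says it rises, holding that “Each electrophile reacted should use two nucleophiles”.

The flasks give 66.6% for elm and 55.9% for birch. From lowest to highest nucleophile, it rises, by 11 percentage points.

    electrophile + nucleophile → acid set free + target (k = 0.480 L mol⁻¹ min⁻¹)
    nucleophile + acid set free ⇌ protonated nucleophile, settled at all times (K = 15000 L mol⁻¹)
    target ⇌ isomer of the product (K = 20.0, k = 0.00620 min⁻¹)
    crystals ⇌ target, rate k4*(cs4 - [target]) while solid is left; crystals form when [target] > cs4 (solubility = 0.220 mM, k = 0.0780 min⁻¹)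

Now take the neighbour of elm with 1.00 equiv of nucleophile, other charges held. Its reach is 50.0% of the charge, so here nucleophile is the limiting reagent. The same reckoning puts mean c(nucleophile) at 6.50 mM, and the pair constant turns that into r = 0.00309 min⁻¹. That gives 33.9% reacted. The flask gives 32.2%. At 3.0 h it still holds 68% of its electrophile, and 36% of its nucleophile is free.

The data stem from a simulated flask from invented constants; scatter was added.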